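**Plan**

- The enabling feature is the C1–C5 ring-fusion bond next to the C2 oxygen, together with oxygens on C5 and C8 that sit 1,4 across C6–C7 of the seven-membered ring on the same (β) face. C2/C1 can therefore be a vinyl diazoketone, and C5–C8 a 1,4-dioxygenated diene whose two oxygens are bridged by one silicon atom.
- Retrosynthesis cuts, in order: the angelate ester at C2–O; C11–CH3 and the C11–O5 ether (α-diazo lactone); the lactone C12–O8; then C8–C9 and C1–C5 of the hydroazulene (formal [4+3]); finally C1–C2, C6–C7 and C5–C6 of the open chain.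
- Forward: (R)-citramalic acid is extended to an acyclic keto aldehyde, the two carbonyls are tied as a cyclic silylene bis(enol ether), and the vinyl diazoketone is installed. Rhodium then closes the cyclopentanone (cyclopropanation) and the cycloheptadiene (Cope) in one flask. The γ-lactone, the oxolane, C13 and the angelate follow.
- Stereochemistry: C4 comes from citramalic acid; C5 from the face of cyclopropanation set by C4; C8 is cis to C5–O through the silylene tether; C7 by hydrogenation opposite the silylene; C10 and C1 by conjugate reduction; C2 by hydroxyl-directed reduction; C11 is fixed by the cage.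

Key step: step 10

Convention: ring compounds carry guaiane numbering (C1–C5 five-membered ring, C1/C5–C10 seven-membered ring, C11/C12 on C7, C13 on C11, C14 on C10, C15 on C4); open-chain precursors use the same atom labels. β is the face of the C4 methyl group and the C5 oxygen, α the other face.

Assumption: the 8β-hydroxy tert-butyl ester 21 does not lactonise until acid is added in step 14; if it does so earlier, the lactone should pass through steps 13 and 14 unchanged.

**Route**

Step 1
Reactants: 1 (R)-citramalic acid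
Product: 2 2-[(4R)-2,2,4-trimethyl-5-oxo-1,3-dioxolan-4-yl]acetic acid
Conditions: Me2C(OMe)2, p-TsOH (cat.), rt
Reagents that add atoms: 2,2-dimethoxypropane, COC(C)(C)OC
Why: Acid-catalysed acetalisation of the α-hydroxy acid closes the five-membered dioxolanone, which masks the tertiary hydroxyl, activates the C5 carboxyl and leaves the CH2CO2H (C2) free; the stereocentre is not touched.

Step 2
Reactants: 2 dioxolanone acid
Product: 4 (3R)-3-hydroxy-3-methyl-4-oxopentanoic acid, via Weinreb amide 3 (not isolated)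
Conditions: MeNH(OMe)·HCl, i-PrMgCl, THF, −20 °C; then MeMgBr, 0 °C; aq. HCl
Reagents that add atoms: methylmagnesium bromide, C[Mg]Br
Why: The magnesium amide opens the activated dioxolanone to a Weinreb amide while the carboxylate stays inert, and Grignard addition stops at the methyl ketone through the chelated tetrahedral intermediate (Weinreb ketone synthesis); the new methyl group is C6.

Step 3
Reactants: 4 hydroxy keto acid
Product: 6 (3R)-3-[(tert-butyldimethylsilyl)oxy]-3-methyl-4-oxopentanoic acid, via silyl ester 5 (not isolated)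
Conditions: TBSOTf, 2,6-lutidine, CH2Cl2, −78 → 0 °C; then K2CO3 (cat.), MeOH
Reagents that add atoms: tert-butyldimethylsilyl triflate, CC(C)(C)[Si](C)(C)OS(=O)(=O)C(F)(F)F
Why: The silyl triflate silylates the hindered tertiary alcohol and the acid, and only the labile silyl ester is cleaved by mild methanolysis (silyl ether protection).

Step 4
Reactants: 6 silyloxy keto acid
Product: 8 (3R)-3-[(tert-butyldimethylsilyl)oxy]-N-methoxy-N,3-dimethyl-4-oxopentanamide, via acyl imidazole 7 (not isolated)
Conditions: CDI, CH2Cl2, rt; then MeNH(OMe)·HCl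
Reagents that add atoms: N,O-dimethylhydroxylamine hydrochloride, CNOC.Cl
Why: Amide formation through the acyl imidazole gives a C2 acyl group that survives enolate and enol-silylation chemistry and later accepts exactly one equivalent of a Grignard reagent.

Step 5
Reactants: 8 keto Weinreb amide
Product: 10 (3R)-5-bromo-3-[(tert-butyldimethylsilyl)oxy]-N-methoxy-N,3-dimethyl-4-oxopentanamide, via silyl enol ether 9 (not isolated)
Conditions: LiHMDS, TMSCl, THF, −78 °C; then NBS, 0 °C
Reagents that add atoms: N-bromosuccinimide, BrN1C(=O)CCC1=O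
Why: The methyl ketone is the only kinetically acidic site (C4 is quaternary, the amide α-CH2 is far less acidic), so its enol silane forms regioselectively and is brominated by NBS (α-bromination of a silyl enol ether).

Step 6
Reactants: 10 bromoketone; 11 tert-butyl 4-oxobutanoate
Product: 13 tert-butyl (6R)-6-[(tert-butyldimethylsilyl)oxy]-3-formyl-8-[methoxy(methyl)amino]-6-methyl-5,8-dioxooctanoate, via enamine 12 (not isolated)
Conditions: 11, pyrrolidine, 4 Å MS, MeCN, 0 °C; then 10, rt; aq. AcOH/NaOAc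
Reagents that add atoms: water, O
Why: Stork enamine alkylation: the aldehyde enamine is C-alkylated by the reactive α-bromoketone (C6–C7) and hydrolysis should give the 1,4-keto aldehyde; the new centre C7 becomes trigonal in step 7, so its configuration does not matter.

Step 7
Reactants: 13 keto aldehyde
Product: 14 cyclic di-tert-butylsilylene bis(enol ether) (2,2-di-tert-butyl-1,3,2-dioxasilepine)
Conditions: t-Bu2Si(OTf)2, Et3N, CH2Cl2 (0.02 M), 0 °C → rt
Reagents that add atoms: di-tert-butylsilyl bis(trifluoromethanesulfonate), CC(C)(C)[Si](OS(=O)(=O)C(F)(F)F)(OS(=O)(=O)C(F)(F)F)C(C)(C)C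
Why: Soft enolisation of both carbonyls with the silyl bis(triflate) and amine (enol silylation) closes a seven-membered ring, which forces O5 cis to C7 and O8 cis to C6; C5 can enolise only toward C6, and ester and Weinreb amide are not enolised under these conditions.

Step 8
Reactants: 14 silylene dienol ether; 15 methallylmagnesium chloride
Product: 16 methallyl ketone
Conditions: THF, −78 °C; aq. NH4Cl
Reagents that add atoms: none
Why: Weinreb ketone synthesis: the chelated adduct prevents over-addition, and the tert-butyl ester and the silyl enol ethers should not react with the allylic Grignard reagent at −78 °C (C1–C2 bond).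

Step 9
Reactants: 16 methallyl ketone
Product: 17 vinyl diazoketone
Conditions: p-ABSA, DBU, MeCN, 0 °C; used at once
Reagents that add atoms: 4-acetamidobenzenesulfonyl azide, CC(=O)Nc1ccc(cc1)S(=O)(=O)N=[N+]=[N-]
Why: Regitz diazo transfer to the doubly activated C1 methylene (α to the ketone and allylic), the usual entry to vinyl diazocarbonyl compounds; C3 is far less acidic, and any conjugated enone isomer converges through the same dienolate.

Step 10
Reactants: 17 vinyl diazoketone
Product: 19 silylene-bridged 2-oxohydroazula-1(10),6-diene, via divinylcyclopropane 18 (not isolated)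
Conditions: Rh2(O2CC7H15)4 (1 mol %), hexanes, slow addition, 25 → 60 °C
Reagents that add atoms: none
Why: Rh(II) turns the diazo group into a vinylcarbenoid at C1, which adds across the tethered C5=C6 enol ether (C1–C5 and C1–C6) to give the siloxy bicyclo[3.1.0]hexanone 18; this cis-divinylcyclopropane undergoes a [3,3] shift through a boat transition state that forms C8–C9 and cleaves the temporary C1–C6 bond. The closest known reaction type is the rhodium-catalysed tandem cyclopropanation/Cope rearrangement (formal [4+3]) of vinyl diazocarbonyl compounds with dienes, including cyclic dienes such as furans and cyclohexadiene and intramolecular cases. The cyclopentanone closes by intramolecular carbenoid addition through the three-atom tether C2–C4 (bicyclo[3.1.0]hexan-2-one), the cycloheptadiene by sigmatropic ring expansion of the cyclopropane. C5 is set by the face of C5=C6 that is attacked, under control of C4: the chain should approach so that the 4-silyloxy group lies next to the small C6–H and not next to the ring oxygen with its di-tert-butylsilyl group, which places O5 trans to O4; C8 follows stereospecifically, because the silylene holds O8 inside the boat on the side of O5, so the C8–O bond ends cis to C5–O. The step needs the cis-divinyl arrangement, secured by the ring-enforced Z geometry of the C5 enol ether, and addition to C5=C6 and not C7=C8, secured by the five-membered tether.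

Step 11
Reactants: 19 dienone
Product: 20 7αH-dihydro compound
Conditions: [Ir(cod)(PCy3)(py)]PF6 (5 mol %), H2 (1 atm), CH2Cl2, 0 °C
Reagents that add atoms: none
Why: Homogeneous iridium-catalysed hydrogenation of the trisubstituted C6=C7 bond; the silylene bridge with its tert-butyl groups covers the β face, so hydrogen should enter from the α face and push C11 to the β side, while the tetrasubstituted enone is left.

Step 12
Reactants: 20 silylene
Product: 21 5β,8β-diol tert-butyl ester
Conditions: HF·pyridine, pyridine, THF, 0 °C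
Reagents that add atoms: none
Why: Fluoride cleavage of the dialkoxy-di-tert-butylsilane (standard removal of a silylene acetal) under buffered conditions in which the tertiary TBS ether, the tert-butyl ester and the enone should survive.

Step 13
Reactants: 21 enone diol
Product: 22 saturated trans-fused ketone (1αH,10βH)
Conditions: Cu(OAc)2·H2O (5 mol %), 1,2-bis(diphenylphosphino)benzene (5 mol %), (EtO)2MeSiH, t-BuOH, toluene, rt; NH4F work-up
Reagents that add atoms: none
Why: Copper hydride conjugate reduction of the enone: hydride should add to C10 from the β face because C6–C8 of the seven-membered ring hang below the enone plane (C6 is α on C5), and protonation of the enolate at C1 should give the trans-fused ketone, with C1 still epimerisable next to the ketone so that a cis/trans mixture can be equilibrated before step 14.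

Step 14
Reactants: 22 β-hydroxy ketone
Product: 24 2α,5β-dihydroxy 12,8β-lactone, via triol ester 23 (not isolated)
Conditions: Me4NBH(OAc)3, MeCN/AcOH, −20 °C; then p-TsOH·H2O (cat.), toluene, 60 °C
Reagents that add atoms: none
Why: Hydroxyl-directed reduction of a β-hydroxy ketone (Saksena–Evans): the borohydride bound to the 5β-hydroxyl delivers hydride to the β face of C2 and gives the 2α-alcohol, after which acid converts the tert-butyl ester and the cis 8β-hydroxyl into the cis-fused γ-lactone (acid-catalysed lactonisation).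

Step 15
Reactants: 24 diol lactone
Product: 25 2α-triethylsilyl ether
Conditions: TESCl, imidazole, DMF, 0 °C
Reagents that add atoms: chlorotriethylsilane, CC[Si](Cl)(CC)CC
Why: Silyl ether formation at the secondary alcohol only (the tertiary 5-OH is inert to the silyl chloride), so that the enolate steps meet no acidic O–H apart from the hindered tertiary one.

Step 16
Reactants: 25 lactone
Product: 27 α-diazo lactone, via trifluoroacetyl lactone 26 (not isolated)
Conditions: LiHMDS (2.3 equiv), THF, −78 °C; CF3CO2CH2CF3; then MsN3, Et3N, H2O, MeCN, rt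
Reagents that add atoms: methanesulfonyl azide, CS(=O)(=O)N=[N+]=[N-]
Why: Detrifluoroacetylative diazo transfer: Claisen trifluoroacetylation activates the lactone α-carbon C11, and sulfonyl azide transfer with loss of the trifluoroacetyl group gives the α-diazo lactone.

Step 17
Reactants: 27 α-diazo lactone
Product: 28 5β,11-epoxy lactone (C11–H)
Conditions: Rh2(OPiv)4 (1 mol %), CH2Cl2 (0.005 M), −40 → 0 °C
Reagents that add atoms: none
Why: Intramolecular rhodium carbenoid O–H insertion into the 5β-hydroxyl closes the oxolane (C11–O5); the cis-fused lactone holds C11 over the β face next to O5, and a bulky carboxylate ligand at low temperature should hold back 1,2-hydride migration from C7.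

Step 18
Reactants: 28 ether lactone
Product: 29 11-methyl compound
Conditions: LDA, THF, −78 °C; MeI, −78 → −40 °C
Reagents that add atoms: iodomethane, CI
Why: Alkylation of the α-alkoxy lactone enolate; C11 is held by the lactone and the oxolane ring, so the methyl group can enter only from the outer face, which is the configuration of the target.

Step 19
Reactants: 29 bis-silyl ether
Product: 30 2α,4α-diol
Conditions: 48% aq. HF, MeCN, rt
Reagents that add atoms: none
Why: Acidic fluoride cleavage of the secondary TES and the tertiary TBS ether (silyl ether deprotection); lactone, cyclic ether and tertiary alcohol should be stable.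

Step 20
Reactants: 30 diol; 31 angelic acid
Product: 33 CNP0293659.1, via mixed anhydride 32 (not isolated)
Conditions: 31, 2,4,6-trichlorobenzoyl chloride, Et3N, toluene, rt; then 30, 80 °C
Reagents that add atoms: none
Why: Yamaguchi esterification through the trichlorobenzoyl mixed anhydride, run without DMAP to avoid Z→E isomerisation of the angelate; only the secondary 2α-hydroxyl is acylated, with retention at C2, and the tertiary 4-OH stays free.

**Compound list**

1 | (R)-citramalic acid, (2R)-2-hydroxy-2-methylbutanedioic acid | OC(=O)C[C@@](C)(O)C(O)=O | starting material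
2 | 2-[(4R)-2,2,4-trimethyl-5-oxo-1,3-dioxolan-4-yl]acetic acid | OC(=O)C[C@@]1(C)OC(C)(C)OC1=O | intermediate
3 | (3R)-3-hydroxy-4-[methoxy(methyl)amino]-3-methyl-4-oxobutanoic acid (magnesium salt in the flask) | OC(=O)C[C@@](C)(O)C(=O)N(C)OC | intermediate (not isolated)
4 | (3R)-3-hydroxy-3-methyl-4-oxopentanoic acid | OC(=O)C[C@@](C)(O)C(C)=O | intermediate
5 | tert-butyldimethylsilyl (3R)-3-[(tert-butyldimethylsilyl)oxy]-3-methyl-4-oxopentanoate | CC(C)(C)[Si](C)(C)OC(=O)C[C@@](C)(O[Si](C)(C)C(C)(C)C)C(C)=O | intermediate (not isolated)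
6 | (3R)-3-[(tert-butyldimethylsilyl)oxy]-3-methyl-4-oxopentanoic acid | OC(=O)C[C@@](C)(O[Si](C)(C)C(C)(C)C)C(C)=O | intermediate
7 | (3R)-3-[(tert-butyldimethylsilyl)oxy]-1-(imidazol-1-yl)-3-methylpentane-1,4-dione | O=C(C[C@@](C)(O[Si](C)(C)C(C)(C)C)C(C)=O)n1ccnc1 | intermediate (not isolated)
8 | (3R)-3-[(tert-butyldimethylsilyl)oxy]-N-methoxy-N,3-dimethyl-4-oxopentanamide | CON(C)C(=O)C[C@@](C)(O[Si](C)(C)C(C)(C)C)C(C)=O | intermediate
9 | (3R)-3-[(tert-butyldimethylsilyl)oxy]-N-methoxy-N,3-dimethyl-4-[(trimethylsilyl)oxy]pent-4-enamide | CON(C)C(=O)C[C@@](C)(O[Si](C)(C)C(C)(C)C)C(=C)O[Si](C)(C)C | intermediate (not isolated)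
10 | (3R)-5-bromo-3-[(tert-butyldimethylsilyl)oxy]-N-methoxy-N,3-dimethyl-4-oxopentanamide | CON(C)C(=O)C[C@@](C)(O[Si](C)(C)C(C)(C)C)C(=O)CBr | intermediate
11 | tert-butyl 4-oxobutanoate | O=CCCC(=O)OC(C)(C)C | starting material
12 | tert-butyl (3E)-4-(pyrrolidin-1-yl)but-3-enoate | O=C(C/C=C/N1CCCC1)OC(C)(C)C | intermediate (not isolated)
13 | tert-butyl (6R)-6-[(tert-butyldimethylsilyl)oxy]-3-formyl-8-[methoxy(methyl)amino]-6-methyl-5,8-dioxooctanoate (both C3 epimers) | CON(C)C(=O)C[C@@](C)(O[Si](C)(C)C(C)(C)C)C(=O)CC(C=O)CC(=O)OC(C)(C)C | intermediate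
14 | tert-butyl 2-{2,2-di-tert-butyl-4-[(2R)-2-[(tert-butyldimethylsilyl)oxy]-4-[methoxy(methyl)amino]-4-oxobutan-2-yl]-1,3,2-dioxasilepin-6-yl}acetate | CON(C)C(=O)C[C@@](C)(O[Si](C)(C)C(C)(C)C)C1=CC(CC(=O)OC(C)(C)C)=CO[Si](C(C)(C)C)(C(C)(C)C)O1 | intermediate
15 | methallylmagnesium chloride (2-methylprop-2-en-1-ylmagnesium chloride) | CC(=C)C[Mg]Cl | starting material
16 | tert-butyl 2-{2,2-di-tert-butyl-4-[(2R)-2-[(tert-butyldimethylsilyl)oxy]-6-methyl-4-oxohept-6-en-2-yl]-1,3,2-dioxasilepin-6-yl}acetate | CC(=C)CC(=O)C[C@@](C)(O[Si](C)(C)C(C)(C)C)C1=CC(CC(=O)OC(C)(C)C)=CO[Si](C(C)(C)C)(C(C)(C)C)O1 | intermediate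
17 | tert-butyl 2-{2,2-di-tert-butyl-4-[(2R)-2-[(tert-butyldimethylsilyl)oxy]-5-diazo-6-methyl-4-oxohept-6-en-2-yl]-1,3,2-dioxasilepin-6-yl}acetate | CC(=C)C(=[N+]=[N-])C(=O)C[C@@](C)(O[Si](C)(C)C(C)(C)C)C1=CC(CC(=O)OC(C)(C)C)=CO[Si](C(C)(C)C)(C(C)(C)C)O1 | intermediate
18 | cis-divinylcyclopropane: 1-isopropenyl-4-methyl-4α-(TBS-oxy)bicyclo[3.1.0]hexan-2-one (cyclopropane C1/C5/C6) whose C5–O and C6–C7=C8–O are closed by the di-tert-butylsilylene to a seven-membered ring (C7 bears CH2CO2tBu); isopropenyl, the C5 oxygen and C7 on one face of the cyclopropane | O=C1C[C@@](C)(O[Si](C)(C)C(C)(C)C)[C@@]23O[Si](C(C)(C)C)(C(C)(C)C)OC=C(CC(=O)OC(C)(C)C)[C@@H]2[C@@]13C(C)=C | intermediate (not isolated)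
19 | tert-butyl 4α-[(tert-butyldimethylsilyl)oxy]-5β,8β-[(di-tert-butylsilanediyl)dioxy]-2-oxo-13-norguaia-1(10),6-dien-12-oate | O=C1C[C@@](C)(O[Si](C)(C)C(C)(C)C)[C@@]23C=C(CC(=O)OC(C)(C)C)[C@@H](CC(C)=C12)O[Si](C(C)(C)C)(C(C)(C)C)O3 | intermediate
20 | tert-butyl 4α-[(tert-butyldimethylsilyl)oxy]-5β,8β-[(di-tert-butylsilanediyl)dioxy]-2-oxo-7αH-13-norguai-1(10)-en-12-oate | O=C1C[C@@](C)(O[Si](C)(C)C(C)(C)C)[C@@]23C[C@H](CC(=O)OC(C)(C)C)[C@@H](CC(C)=C12)O[Si](C(C)(C)C)(C(C)(C)C)O3 | intermediate
21 | tert-butyl 4α-[(tert-butyldimethylsilyl)oxy]-5β,8β-dihydroxy-2-oxo-7αH-13-norguai-1(10)-en-12-oate | O=C1C[C@@](C)(O[Si](C)(C)C(C)(C)C)[C@@]2(O)C[C@H](CC(=O)OC(C)(C)C)[C@H](O)CC(C)=C12 | intermediate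
22 | tert-butyl 4α-[(tert-butyldimethylsilyl)oxy]-5β,8β-dihydroxy-2-oxo-1αH,7αH,10βH-13-norguaian-12-oate | O=C1C[C@@](C)(O[Si](C)(C)C(C)(C)C)[C@@]2(O)C[C@H](CC(=O)OC(C)(C)C)[C@H](O)C[C@@H](C)[C@H]12 | intermediate
23 | tert-butyl 4α-[(tert-butyldimethylsilyl)oxy]-2α,5β,8β-trihydroxy-1αH,7αH,10βH-13-norguaian-12-oate | O[C@H]1C[C@@](C)(O[Si](C)(C)C(C)(C)C)[C@@]2(O)C[C@H](CC(=O)OC(C)(C)C)[C@H](O)C[C@@H](C)[C@H]12 | intermediate (not isolated)
24 | 4α-[(tert-butyldimethylsilyl)oxy]-2α,5β-dihydroxy-1αH,7αH,10βH-13-norguaian-12,8β-olide | O[C@H]1C[C@@](C)(O[Si](C)(C)C(C)(C)C)[C@@]2(O)C[C@@H]3CC(=O)O[C@@H]3C[C@@H](C)[C@H]12 | intermediate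
25 | 4α-[(tert-butyldimethylsilyl)oxy]-5β-hydroxy-2α-[(triethylsilyl)oxy]-1αH,7αH,10βH-13-norguaian-12,8β-olide | CC[Si](CC)(CC)O[C@H]1C[C@@](C)(O[Si](C)(C)C(C)(C)C)[C@@]2(O)C[C@@H]3CC(=O)O[C@@H]3C[C@@H](C)[C@H]12 | intermediate
26 | 11-(trifluoroacetyl) derivative of 25 (C11 unspecified, enolised) | CC[Si](CC)(CC)O[C@H]1C[C@@](C)(O[Si](C)(C)C(C)(C)C)[C@@]2(O)C[C@@H]3C(C(=O)C(F)(F)F)C(=O)O[C@@H]3C[C@@H](C)[C@H]12 | intermediate (not isolated)
27 | 11-diazo-4α-[(tert-butyldimethylsilyl)oxy]-5β-hydroxy-2α-[(triethylsilyl)oxy]-1αH,7αH,10βH-13-norguaian-12,8β-olide | CC[Si](CC)(CC)O[C@H]1C[C@@](C)(O[Si](C)(C)C(C)(C)C)[C@@]2(O)C[C@@H]3C(=[N+]=[N-])C(=O)O[C@@H]3C[C@@H](C)[C@H]12 | intermediate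
28 | 4α-[(tert-butyldimethylsilyl)oxy]-5β,11-epoxy-2α-[(triethylsilyl)oxy]-1αH,7αH,10βH-13-norguaian-12,8β-olide (H-11 on the outer face of the cage) | CC[Si](CC)(CC)O[C@H]1C[C@@](C)(O[Si](C)(C)C(C)(C)C)[C@@]23C[C@H]4[C@@H](C[C@@H](C)[C@H]12)OC(=O)[C@H]4O3 | intermediate
29 | 4α-[(tert-butyldimethylsilyl)oxy]-5β,11-epoxy-2α-[(triethylsilyl)oxy]-1αH,7αH,10βH-guaian-12,8β-olide (C13 on the outer face) | CC[Si](CC)(CC)O[C@H]1C[C@@](C)(O[Si](C)(C)C(C)(C)C)[C@@]23C[C@H]4[C@@H](C[C@@H](C)[C@H]12)OC(=O)[C@@]4(C)O3 | intermediate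
30 | 2α,4α-dihydroxy-5β,11-epoxy-1αH,7αH,10βH-guaian-12,8β-olide | O[C@H]1C[C@@](C)(O)[C@@]23C[C@H]4[C@@H](C[C@@H](C)[C@H]12)OC(=O)[C@@]4(C)O3 | intermediate
31 | angelic acid, (2Z)-2-methylbut-2-enoic acid | C/C=C(/C)C(O)=O | starting material
32 | angelic 2,4,6-trichlorobenzoic anhydride | C/C=C(/C)C(=O)OC(=O)c1c(Cl)cc(Cl)cc1Cl | intermediate (not isolated)
33 | CNP0293659.1, 2α-angeloyloxy-4α-hydroxy-5β,11-epoxy-1αH,7αH,10βH-guaian-12,8β-olide; (1R,2S,4R,5R,7S,8R,10R,11S) in guaiane numbering | C/C=C(/C)C(=O)O[C@H]1C[C@@](C)(O)[C@@]23C[C@H]4[C@@H](C[C@@H](C)[C@H]12)OC(=O)[C@@]4(C)O3 | target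

**Step count**

Total steps: 20. Longest linear sequence: 20 steps (1 → 33); 11, 15 and 31 are bought.

**Steps most likely to fail**

1. Step 10. The carbenoid may add to the other face of C5=C6 (wrong C5 relative to C4), or the silylene substituents may crowd the boat so that the siloxycyclopropane opens before it rearranges. Formation of the cyclic bis(enol ether) in step 7 could also fail, and this fallback bypasses it as well.
Fallback (sets out from 13, returns at 21): the tether is given up and an open-chain diene is used. Soft enolisation of 13 with TESOTf/Et3N should give the open-chain bis(triethylsilyl) dienol ether F1 (C5=C6 Z, C7=C8 E, enriched by equilibration or separated). Methallyl Grignard addition then gives the methallyl ketone F2, and diazo transfer the vinyl diazoketone F3. The same rhodium step, now through an unencumbered boat with the (E)-silyloxy group outside, should give the 5β,8α-bis(triethylsilyloxy) dienone F4. Selective methanolysis of the secondary allylic silyl ether (PPTS, MeOH) gives the 8α-alcohol F5. Its hydroxyl directs the iridium hydrogenation to the α face, giving the 7αH alcohol F6. Mitsunobu inversion with 4-nitrobenzoic acid (PPh3, DIAD) gives the 8β-(4-nitrobenzoate) F7, and methanolysis (K2CO3, MeOH) the 8β-alcohol F8. HF·pyridine then removes the tertiary triethylsilyl ether and gives 21.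

2. Step 13. Hydride may be delivered to the α face of C10, or the enolate may be protonated from the β face, so that the C10 or the C1 epimer forms.
Fallback (sets out from 21, returns at 22): hydroxyl-directed hydrogenation with [Ir(cod)(PCy3)(py)]PF6 under hydrogen pressure. The 5β- and 8β-hydroxyls both bind the metal on the β face, so both hydrogens enter there. This fixes 10β-H and gives the cis-fused ketone F9 (1β-H). Base equilibration (DBU, toluene) then epimerises C1 next to the ketone to the trans-fused 22.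

3. Step 17. 1,2-Hydride migration from C7 in the carbenoid (butenolide formation) or intermolecular reaction of the diazo lactone may outrun the O–H insertion.
Fallback (sets out from 25, returns at 29): the methyl group is put in first and the ether closed by substitution. Methylation of the lactone enolate (LDA 2.2 equiv, MeI) gives the α-methyl lactone F10. Bromination of its enolate from the convex face (LDA, then CBr4) gives the tertiary α-bromo lactone F11. Silver-assisted intramolecular displacement of bromide by the 5β-hydroxyl (AgOTf, 2,6-di-tert-butylpyridine, CH2Cl2) closes the oxolane with inversion and gives 29.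

**Further compounds**

F1 | step 10 | tert-butyl (3E,4Z,6R)-6-[(tert-butyldimethylsilyl)oxy]-8-[methoxy(methyl)amino]-6-methyl-8-oxo-5-[(triethylsilyl)oxy]-3-{[(triethylsilyl)oxy]methylidene}oct-4-enoate | CON(C)C(=O)C[C@@](C)(O[Si](C)(C)C(C)(C)C)/C(O[Si](CC)(CC)CC)=C/C(CC(=O)OC(C)(C)C)=C/O[Si](CC)(CC)CC
F2 | step 10 | methallyl ketone from F1 (Weinreb amide replaced by CH2C(CH3)=CH2 ketone) | CC(=C)CC(=O)C[C@@](C)(O[Si](C)(C)C(C)(C)C)/C(O[Si](CC)(CC)CC)=C/C(CC(=O)OC(C)(C)C)=C/O[Si](CC)(CC)CC
F3 | step 10 | open-chain vinyl diazoketone (diazo at C1 of F2) | CC(=C)C(=[N+]=[N-])C(=O)C[C@@](C)(O[Si](C)(C)C(C)(C)C)/C(O[Si](CC)(CC)CC)=C/C(CC(=O)OC(C)(C)C)=C/O[Si](CC)(CC)CC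
F4 | step 10 | tert-butyl 4α-[(tert-butyldimethylsilyl)oxy]-2-oxo-5β,8α-bis[(triethylsilyl)oxy]-13-norguaia-1(10),6-dien-12-oate | O=C1C[C@@](C)(O[Si](C)(C)C(C)(C)C)[C@@]2(O[Si](CC)(CC)CC)C=C(CC(=O)OC(C)(C)C)[C@@H](O[Si](CC)(CC)CC)CC(C)=C12
F5 | step 10 | tert-butyl 4α-[(tert-butyldimethylsilyl)oxy]-8α-hydroxy-2-oxo-5β-[(triethylsilyl)oxy]-13-norguaia-1(10),6-dien-12-oate | O=C1C[C@@](C)(O[Si](C)(C)C(C)(C)C)[C@@]2(O[Si](CC)(CC)CC)C=C(CC(=O)OC(C)(C)C)[C@@H](O)CC(C)=C12
F6 | step 10 | tert-butyl 4α-[(tert-butyldimethylsilyl)oxy]-8α-hydroxy-2-oxo-5β-[(triethylsilyl)oxy]-7αH-13-norguai-1(10)-en-12-oate | O=C1C[C@@](C)(O[Si](C)(C)C(C)(C)C)[C@@]2(O[Si](CC)(CC)CC)C[C@H](CC(=O)OC(C)(C)C)[C@@H](O)CC(C)=C12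
F7 | step 10 | tert-butyl 4α-[(tert-butyldimethylsilyl)oxy]-8β-[(4-nitrobenzoyl)oxy]-2-oxo-5β-[(triethylsilyl)oxy]-7αH-13-norguai-1(10)-en-12-oate | O=C1C[C@@](C)(O[Si](C)(C)C(C)(C)C)[C@@]2(O[Si](CC)(CC)CC)C[C@H](CC(=O)OC(C)(C)C)[C@H](OC(=O)c3ccc(cc3)[N+](=O)[O-])CC(C)=C12
F8 | step 10 | tert-butyl 4α-[(tert-butyldimethylsilyl)oxy]-8β-hydroxy-2-oxo-5β-[(triethylsilyl)oxy]-7αH-13-norguai-1(10)-en-12-oate | O=C1C[C@@](C)(O[Si](C)(C)C(C)(C)C)[C@@]2(O[Si](CC)(CC)CC)C[C@H](CC(=O)OC(C)(C)C)[C@H](O)CC(C)=C12
F9 | step 13 | tert-butyl 4α-[(tert-butyldimethylsilyl)oxy]-5β,8β-dihydroxy-2-oxo-1βH,7αH,10βH-13-norguaian-12-oate (cis-fused C1 epimer of 22) | O=C1C[C@@](C)(O[Si](C)(C)C(C)(C)C)[C@@]2(O)C[C@H](CC(=O)OC(C)(C)C)[C@H](O)C[C@@H](C)[C@@H]12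
F10 | step 17 | 4α-[(tert-butyldimethylsilyl)oxy]-5β-hydroxy-2α-[(triethylsilyl)oxy]-1αH,7αH,10βH-guaian-12,8β-olide (C11 epimers) | CC[Si](CC)(CC)O[C@H]1C[C@@](C)(O[Si](C)(C)C(C)(C)C)[C@@]2(O)C[C@@H]3C(C)C(=O)O[C@@H]3C[C@@H](C)[C@H]12
F11 | step 17 | 11-bromo-4α-[(tert-butyldimethylsilyl)oxy]-5β-hydroxy-2α-[(triethylsilyl)oxy]-1αH,7αH,10βH-guaian-12,8β-olide (bromine on the outer face) | CC[Si](CC)(CC)O[C@H]1C[C@@](C)(O[Si](C)(C)C(C)(C)C)[C@@]2(O)C[C@@H]3[C@@](C)(Br)C(=O)O[C@@H]3C[C@@H](C)[C@H]12
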